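**Retrosynthetic overview**

- The strategy rests on ring B, the cross-conjugated dienone C5–C6=C7(C11)–C8(=O)–C9=C10. It is a cyclopentenone C5–C6–C8(=O)–C9=C10 enlarged by the single carbon C7, and C7 must carry a handle for C11. Ring A is C1(OH)–C2–C3(O-angeloyl)–C4(Me)–C5(Me)–C10.
- C11–OOH comes from cobalt hydroperoxysilylation of a C7 isopropenyl group, C7–C11 from Suzuki coupling of a C7 bromide, and C7 with its bromine from dibromocarbene insertion into the C6–C8 bond of the C8 silyl dienol ether.
- The hydrindenone (ring A plus the five-membered ring) comes from a Pauson–Khand cyclisation of a 1,7-enyne, which forms C5–C10, C6–C8 and C8–C9 and sets C5.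
- A C3 oxygen of the target configuration would be syn-axial to the new C5 methyl in that cyclisation and would favour the wrong C5 epimer. C3 is therefore carried through as its equatorial epimer and corrected afterwards by oxidation and reduction, before the angelate is put on.
- The enyne comes from an acetate aldol (C1) and a syn-selective (Z)-2-methylcrotylboration (C3, C4). Ring order: ring A and the cyclopentenone together, then ring B by expansion.

Key step: step 12

Remark: the chelated titanium enolate of the (S)-configured auxiliary 2 is taken to add to the alkynal so that the (R)-carbinol 4 is the major adduct; the two adducts are diastereomers and 4 is carried on after chromatographic separation.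

**Step 1**
Reactants: 1 3-(trimethylsilyl)prop-2-ynal; 2 1-[(4S)-4-benzyl-2-thioxo-1,3-thiazolidin-3-yl]ethan-1-one
Product: 4 (3R)-1-[(4S)-4-benzyl-2-thioxo-1,3-thiazolidin-3-yl]-3-hydroxy-5-(trimethylsilyl)pent-4-yn-1-one, via chlorotitanium enolate 3 (not isolated)
Conditions: TiCl4, i-Pr2NEt, CH2Cl2, −40 °C; then 1, −78 °C
Reagents that add atoms: none
Why: Titanium-mediated acetate aldol addition of an N-acetylthiazolidinethione (Nagao/Crimmins type): the thiocarbonyl-chelated enolate is shielded on one face by the benzyl group, so the alkynal should give the (R)-carbinol that becomes C1, and the minor diastereomer is removed by chromatography.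

**Step 2**
Reactants: 4
Product: 5 (3R)-1-[(4S)-4-benzyl-2-thioxo-1,3-thiazolidin-3-yl]-3-[(tert-butyldimethylsilyl)oxy]-5-(trimethylsilyl)pent-4-yn-1-one
Conditions: TBSOTf, 2,6-lutidine, CH2Cl2, −78 → 0 °C
Reagents that add atoms: tert-butyldimethylsilyl triflate, CC(C)(C)[Si](C)(C)OS(=O)(=O)C(F)(F)F
Why: Silyl triflate silylation of a secondary alcohol with a non-nucleophilic base leaves the activated N-acyl thiazolidinethione untouched, which imidazole would not.

**Step 3**
Reactants: 5
Product: 6 (3R)-3-[(tert-butyldimethylsilyl)oxy]-5-(trimethylsilyl)pent-4-ynal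
Conditions: DIBAL-H, CH2Cl2, −78 °C
Reagents that add atoms: none
Why: DIBAL-H reduces N-acylthiazolidinethiones to a chelated aluminium hemiaminal that collapses to the aldehyde only on work-up, so over-reduction is not expected and C1, which is not α to the carbonyl, is not at risk.

**Step 4**
Reactants: 7 (Z)-2-bromobut-2-ene; 8 2-(iodomethyl)-4,4,5,5-tetramethyl-1,3,2-dioxaborolane
Product: 10 2-[(2Z)-2-methylbut-2-en-1-yl]-4,4,5,5-tetramethyl-1,3,2-dioxaborolane, via (E)-but-2-en-2-yllithium 9 (not isolated)
Conditions: t-BuLi (2 equiv), Et2O, −78 °C; then 8, −78 → 23 °C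
Reagents that add atoms: none
Why: Bromine–lithium exchange with retention of alkene geometry, then Matteson-type homologation: the alkenyl boron ate complex undergoes a 1,2-metallate shift with loss of iodide and gives the allylboronate with the γ-methyl cis to CH2B.

**Step 5**
Reactants: 6; 10
Product: 12 (3R,4R,6R)-6-[(tert-butyldimethylsilyl)oxy]-2,3-dimethyl-8-(trimethylsilyl)oct-1-en-7-yn-4-ol, via pinacol borate ester 11 (not isolated)
Conditions: (S)-TRIP [(S)-3,3'-bis(2,4,6-triisopropylphenyl)-1,1'-binaphthyl-2,2'-diyl hydrogen phosphate] (5 mol%), 4 Å MS, toluene, −30 → 0 °C; aqueous NaHCO3 work-up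
Reagents that add atoms: none
Why: Chiral phosphoric acid-catalysed allylboration through a closed chair transition state: the (Z)-γ-methyl group gives the 3,4-syn product, and (S)-TRIP, hydrogen-bonded to the boronate oxygen, should direct attack to the Si face of the aldehyde, which sets C3 as (R) (1,3-anti to C1, on purpose the epimer of the target) and C4 as (R), the remote β-silyloxy centre exerting little bias in a closed transition state.

**Step 6**
Reactants: 12
Product: 13 (3R,4R,6R)-6-[(tert-butyldimethylsilyl)oxy]-2,3-dimethyloct-1-en-7-yn-4-ol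
Conditions: K2CO3, MeOH, 0 → 23 °C
Reagents that add atoms: none
Why: Methanolysis of the alkynyl C–Si bond (protodesilylation) is selective for the trimethylsilylalkyne over the tert-butyldimethylsilyl ether.

**Step 7**
Reactants: 13
Product: 15 (4R,6R,7R,7aR)-4-[(tert-butyldimethylsilyl)oxy]-6-hydroxy-7,7a-dimethyl-1,4,5,6,7,7a-hexahydro-2H-inden-2-one (C1 silyloxy and C4 methyl cis, C3 hydroxyl trans to the angular C5 methyl), via alkyne–hexacarbonyldicobalt complex 14 (not isolated)
Conditions: Co2(CO)8, CH2Cl2, 23 °C; then N-methylmorpholine N-oxide, CH2Cl2, 0 → 23 °C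
Reagents that add atoms: Co2(CO)8 (source of the C8 carbonyl), [Co].[Co].[C-]#[O+].[C-]#[O+].[C-]#[O+].[C-]#[O+].[C-]#[O+].[C-]#[O+].[C-]#[O+].[C-]#[O+]
Why: Intramolecular Pauson–Khand [2+2+1] cyclisation of a 1,7-enyne forms C5–C10, C6–C8 and C8–C9; in the chair-like tether the C3 hydroxyl and C4 methyl sit equatorial and the C1 silyloxy group axial, away from the cobalt cluster, so the alkene should insert with C6 equatorial and the new C5 methyl axial, cis to the C4 methyl and the C1 oxygen.

**Step 8**
Reactants: 15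
Product: 16 (4R,7R,7aR)-4-[(tert-butyldimethylsilyl)oxy]-7,7a-dimethyl-4,5,7,7a-tetrahydro-1H-indene-2,6-dione
Conditions: Dess–Martin periodinane, NaHCO3, CH2Cl2, 0 → 23 °C
Reagents that add atoms: none
Why: Dess–Martin oxidation of the secondary C3 alcohol under buffered, non-basic conditions should spare the β-silyloxy ketone from elimination and leave the enone alone.

**Step 9**
Reactants: 16
Product: 17 (4R,6S,7R,7aR)-4-[(tert-butyldimethylsilyl)oxy]-6-hydroxy-7,7a-dimethyl-1,4,5,6,7,7a-hexahydro-2H-inden-2-one (C1–O, C3–OH, C4–Me and C5–Me all cis)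
Conditions: NaBH4, EtOH, −40 °C
Reagents that add atoms: none
Why: Chemoselective borohydride reduction of a saturated ketone beside a β,β-disubstituted enone (as with the Wieland–Miescher ketone); the axial approach to C3 is blocked by the syn-axial C5 methyl and C1 silyloxy groups, so hydride should enter equatorially and give the axial C3 alcohol, cis to the other three substituents.

**Step 10**
Reactants: 17; 18 angelic acid [(2Z)-2-methylbut-2-enoic acid]
Product: 20 C3 angelate of 17 (1R,3S,4R,5R in the overview numbering; C1–OTBS, C3–O-angeloyl, C4–Me and C5–Me all cis), via angelic 2,4,6-trichlorobenzoic anhydride 19 (not isolated)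
Conditions: 2,4,6-Cl3C6H2COCl, Et3N, toluene, 23 °C; then 17, toluene, 80 °C
Reagents that add atoms: none
Why: Yamaguchi-type esterification through the preformed mixed anhydride without a nucleophilic catalyst transfers the angeloyl group without Z to E isomerisation, here onto a hindered axial alcohol that needs heating.

**Step 11**
Reactants: 20
Product: 22 C8 triethylsilyl dienol ether of 20 (fused 2-silyloxycyclopentadiene with C6=C8 and C9=C10; ring A as in 20), via lithium dienolate 21 (not isolated)
Conditions: LiN(SiMe3)2, THF, −78 °C; then Et3SiCl, Et3N, −78 → 0 °C; used at once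
Reagents that add atoms: chlorotriethylsilane, CC[Si](CC)(CC)Cl
Why: Kinetic deprotonation of the enone at the α′-carbon C6 with a hindered amide base and O-silylation gives the cross-conjugated 2-silyloxydiene, since the γ-hydrogen at C1 and the γ-hydrogens of the angelate are kinetically less acidic.

**Step 12**
Reactants: 22; 23 bromoform
Product: 25 7-bromo cross-conjugated dienone (C5–C6=C7(Br)–C8(=O)–C9=C10; C1–OTBS, C3–O-angeloyl, C4–Me and C5–Me all cis), via dibromocyclopropane 24 (not isolated)
Conditions: KOt-Bu, pentane, −30 °C, CHBr3 added slowly; then −30 → 23 °C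
Reagents that add atoms: none
Why: tert-Butoxide deprotonates bromoform and the tribromomethyl anion loses bromide to give singlet dibromocarbene, which adds in a concerted [2+1] step to the C6=C8 silyl enol ether bond of 22. The 1-silyloxy-6,6-dibromobicyclo[3.1.0]hexene 24 then ionises the bromide endo to the five-membered ring while the C6–C8 bond opens in a disrotatory two-electron electrocyclic step, and bromide removes the silyl group from the resulting oxocarbenium ion to leave C8=O and C6=C7–Br. The closest known reaction type is the dihalocarbene ring expansion of cyclic silyl enol ethers to 2-halocycloalk-2-enones, including kinetic silyl dienol ethers of cyclohexenones, which give halocycloheptadienones. Ring B is not closed end to end: the cyclopropane closes by cheletropic addition and the six-membered ring arises by enlargement of the five-membered ring through cleavage of the shared C6–C8 bond, so C7 ends between C6 and C8. No stereocentre is created, because C6 and C8 return to sp2 and the face of carbene attack is lost. The step needs site selectivity for C6=C8 over C9=C10 and the angelate alkene, which the oxygen donor (largest HOMO coefficient at C6), the crowded fully substituted C10 and the electron-poor ester alkene secure, and the quaternary C5 blocks aromatisation.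

**Step 13**
Reactants: 25; 26 isopropenylboronic acid pinacol ester
Product: 27 7-isopropenyl cross-conjugated dienone (ring A as in 25)
Conditions: Pd(dppf)Cl2 (5 mol%), K3PO4, THF/H2O, 50 °C
Reagents that add atoms: none
Why: Suzuki–Miyaura coupling of an α-bromo enone, whose C7–Br bond undergoes fast oxidative addition, with the alkenyl boronate under mild phosphate base that the angelate and the silyl ether tolerate.

**Step 14**
Reactants: 27
Product: 28 C11 triethylsilyl peroxide [7-(2-(triethylsilylperoxy)propan-2-yl) dienone; ring A as in 25]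
Conditions: Co(acac)2 (10 mol%), Et3SiH, O2 (1 atm), ClCH2CH2Cl, 23 °C
Reagents that add atoms: dioxygen, O=O; triethylsilane, CC[SiH](CC)CC
Why: Isayama–Mukaiyama hydroperoxysilylation by metal-hydride hydrogen atom transfer: the cobalt hydride delivers H to the terminal CH2 of the only 1,1-disubstituted alkene, and the tertiary C11 radical is captured by O2 and silylated (Markovnikov), while the electron-poor trisubstituted alkenes react more slowly.

**Step 15**
Reactants: 28
Product: 29 CNP0300636.1 (1R,3S,4R,5R; 3-O-angeloyl-11-hydroperoxy-1-hydroxy-6,9-dien-8-one)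
Conditions: HF·pyridine, pyridine, THF, 0 → 23 °C
Reagents that add atoms: none
Why: Fluoride cleavage of both Si–O bonds under weakly acidic conditions removes the peroxide silyl group and the allylic silyl ether without base, so neither the angelate (no 1,3-acyl shift to the cis C1 hydroxyl) nor the hydroperoxide is endangered.

**Compound list**

1 | 3-(trimethylsilyl)prop-2-ynal | C[Si](C)(C)C#CC=O | starting material
2 | 1-[(4S)-4-benzyl-2-thioxo-1,3-thiazolidin-3-yl]ethan-1-one | CC(=O)N1[C@@H](Cc2ccccc2)CSC1=S | starting material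
3 | trichlorotitanium enolate of 2 | C=C(O[Ti](Cl)(Cl)Cl)N1[C@@H](Cc2ccccc2)CSC1=S | intermediate
4 | (3R)-1-[(4S)-4-benzyl-2-thioxo-1,3-thiazolidin-3-yl]-3-hydroxy-5-(trimethylsilyl)pent-4-yn-1-one | C[Si](C)(C)C#C[C@H](O)CC(=O)N1[C@@H](Cc2ccccc2)CSC1=S | intermediate
5 | tert-butyldimethylsilyl ether of 4 | C[Si](C)(C)C#C[C@H](O[Si](C)(C)C(C)(C)C)CC(=O)N1[C@@H](Cc2ccccc2)CSC1=S | intermediate
6 | (3R)-3-[(tert-butyldimethylsilyl)oxy]-5-(trimethylsilyl)pent-4-ynal | C[Si](C)(C)C#C[C@H](O[Si](C)(C)C(C)(C)C)CC=O | intermediate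
7 | (Z)-2-bromobut-2-ene | C/C=C(/C)Br | starting material
8 | 2-(iodomethyl)-4,4,5,5-tetramethyl-1,3,2-dioxaborolane | ICB1OC(C)(C)C(C)(C)O1 | starting material
9 | (E)-but-2-en-2-yllithium (lithium cis to the C3 methyl) | C/C=C(/C)[Li] | intermediate
10 | 2-[(2Z)-2-methylbut-2-en-1-yl]-4,4,5,5-tetramethyl-1,3,2-dioxaborolane | C/C=C(/C)CB1OC(C)(C)C(C)(C)O1 | intermediate
11 | pinacol borate ester of 12 | O(B1OC(C)(C)C(C)(C)O1)[C@@H]([C@H](C)C(C)=C)C[C@@H](O[Si](C)(C)C(C)(C)C)C#C[Si](C)(C)C | intermediate
12 | (3R,4R,6R)-6-[(tert-butyldimethylsilyl)oxy]-2,3-dimethyl-8-(trimethylsilyl)oct-1-en-7-yn-4-ol | O[C@@H]([C@H](C)C(C)=C)C[C@@H](O[Si](C)(C)C(C)(C)C)C#C[Si](C)(C)C | intermediate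
13 | (3R,4R,6R)-6-[(tert-butyldimethylsilyl)oxy]-2,3-dimethyloct-1-en-7-yn-4-ol | O[C@@H]([C@H](C)C(C)=C)C[C@@H](O[Si](C)(C)C(C)(C)C)C#C | intermediate
14 | alkyne–hexacarbonyldicobalt complex of 13 | O[C@@H]([C@H](C)C(C)=C)C[C@@H](O[Si](C)(C)C(C)(C)C)C12C3[Co]1(=C=O)(=C=O)(=C=O)[Co]23(=C=O)(=C=O)=C=O | intermediate
15 | (4R,6R,7R,7aR)-4-[(tert-butyldimethylsilyl)oxy]-6-hydroxy-7,7a-dimethyl-1,4,5,6,7,7a-hexahydro-2H-inden-2-one | O[C@@H]1C[C@@H](O[Si](C)(C)C(C)(C)C)C2=CC(=O)C[C@]2(C)[C@H]1C | intermediate
16 | (4R,7R,7aR)-4-[(tert-butyldimethylsilyl)oxy]-7,7a-dimethyl-4,5,7,7a-tetrahydro-1H-indene-2,6-dione | O=C1C[C@@H](O[Si](C)(C)C(C)(C)C)C2=CC(=O)C[C@]2(C)[C@H]1C | intermediate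
17 | (4R,6S,7R,7aR)-4-[(tert-butyldimethylsilyl)oxy]-6-hydroxy-7,7a-dimethyl-1,4,5,6,7,7a-hexahydro-2H-inden-2-one | O[C@H]1C[C@@H](O[Si](C)(C)C(C)(C)C)C2=CC(=O)C[C@]2(C)[C@H]1C | intermediate
18 | angelic acid, (2Z)-2-methylbut-2-enoic acid | C/C=C(/C)C(=O)O | starting material
19 | (2Z)-2-methylbut-2-enoic 2,4,6-trichlorobenzoic anhydride | C/C=C(/C)C(=O)OC(=O)c1c(Cl)cc(Cl)cc1Cl | intermediate
20 | C3 angelate of 17 (bicyclic enone, all-cis ring A) | C/C=C(/C)C(=O)O[C@H]1C[C@@H](O[Si](C)(C)C(C)(C)C)C2=CC(=O)C[C@]2(C)[C@H]1C | intermediate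
21 | lithium cross-conjugated dienolate of 20 | C/C=C(/C)C(=O)O[C@H]1C[C@@H](O[Si](C)(C)C(C)(C)C)C2=CC(O[Li])=C[C@]2(C)[C@H]1C | intermediate
22 | C8 triethylsilyl dienol ether of 20 (fused 2-silyloxycyclopentadiene) | C/C=C(/C)C(=O)O[C@H]1C[C@@H](O[Si](C)(C)C(C)(C)C)C2=CC(O[Si](CC)(CC)CC)=C[C@]2(C)[C@H]1C | intermediate
23 | bromoform | BrC(Br)Br | starting material
24 | dibromocyclopropane from carbene addition to C6=C8 of 22 (C6 and C8 configuration undefined) | C/C=C(/C)C(=O)O[C@H]1C[C@@H](O[Si](C)(C)C(C)(C)C)C2=CC3(O[Si](CC)(CC)CC)C(Br)(Br)C3[C@]2(C)[C@H]1C | intermediate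
25 | 7-bromo cross-conjugated dienone | C/C=C(/C)C(=O)O[C@H]1C[C@@H](O[Si](C)(C)C(C)(C)C)C2=CC(=O)C(Br)=C[C@]2(C)[C@H]1C | intermediate
26 | isopropenylboronic acid pinacol ester | CC(=C)B1OC(C)(C)C(C)(C)O1 | starting material
27 | 7-isopropenyl cross-conjugated dienone | C/C=C(/C)C(=O)O[C@H]1C[C@@H](O[Si](C)(C)C(C)(C)C)C2=CC(=O)C(C(C)=C)=C[C@]2(C)[C@H]1C | intermediate
28 | C11 triethylsilyl peroxide, C1 tert-butyldimethylsilyl ether of the target | C/C=C(/C)C(=O)O[C@H]1C[C@@H](O[Si](C)(C)C(C)(C)C)C2=CC(=O)C(C(C)(C)OO[Si](CC)(CC)CC)=C[C@]2(C)[C@H]1C | intermediate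
29 | CNP0300636.1 | C/C=C(/C)C(=O)O[C@H]1C[C@@H](O)C2=CC(=O)C(C(C)(C)OO)=C[C@]2(C)[C@H]1C | target

**Step count and risks**

Total steps: 15. Longest linear sequence: 14 steps (steps 1–3 and 5–15; step 4 makes the boronate for step 5).

The three steps most likely to fail:

1. Step 12 (key step). The carbene may add at C9=C10, tert-butoxide may desilylate the dienol ether back to the enone or attack the angelate, the dibromocyclopropane may open incompletely, or the O-silylated cyclohexadienyl cation may undergo a 1,2-shift towards a phenol. The fallback sets out from 22 and inserts a CH2 carbon first, then halogenates it. Furukawa–Simmons–Smith cyclopropanation (Et2Zn, CH2I2) of the enol ether bond gives the silyloxycyclopropane F1. Oxidative ring opening with FeCl3 in DMF (Ito–Saegusa ring expansion) gives the C6 chloro ketone F2. NaOAc in MeOH eliminates HCl to the 7-unsubstituted dienone F3. Iodine and pyridine iodinate C7, the α-carbon whose β-carbon C6 is the accessible one, to give the 7-iodo dienone F4. Suzuki coupling of F4 with 26 under the conditions of step 13 comes back to the route at 27.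

2. Step 14. The C11 radical is allylic (C11–C7–C6) and may capture O2 at C6 instead of C11; hydrogen atom transfer may also reach the ring alkenes or the angelate. The fallback sets out from 27 and forms the C11–O bond by an ene reaction. Conjugate reduction at C6 with [(Ph3P)CuH]6 and isomerisation with DBU give the 7-isopropylidene enone F5. Photooxygenation (O2, tetraphenylporphyrin, hν, CH2Cl2; Schenck ene reaction) abstracts hydrogen from C6, the group geminal to the carbonyl on C7, and places the hydroperoxide on C11 with the C6=C7 bond restored, giving the C1 silyl ether of the target F6. HF·pyridine then comes back to the route at 29.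

3. Step 5. Allyl transfer from the β,γ-disubstituted boronate may be slow, and facial selectivity may erode if catalyst and the C1 centre are mismatched. The fallback sets out from 6 and uses auxiliary control. Evans syn aldol addition of the boron enolate of (4S)-4-benzyl-3-propanoyl-1,3-oxazolidin-2-one (Bu2BOTf, Et3N) gives the (2S,3R)-syn adduct F7. MeNHOMe·HCl and AlMe3 give the Weinreb amide F8. MeMgBr gives the methyl ketone F9. Wittig methylenation with salt-free Ph3P=CH2 at low temperature comes back to the route at 12.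

**Further compounds**

F1 | step 12 | silyloxycyclopropane from CH2 addition to C6=C8 of 22 | C/C=C(/C)C(=O)O[C@H]1C[C@@H](O[Si](C)(C)C(C)(C)C)C2=CC3(O[Si](CC)(CC)CC)CC3[C@]2(C)[C@H]1C
F2 | step 12 | ring-expanded C6 chloro ketone | C/C=C(/C)C(=O)O[C@H]1C[C@@H](O[Si](C)(C)C(C)(C)C)C2=CC(=O)CC(Cl)[C@]2(C)[C@H]1C
F3 | step 12 | 7-unsubstituted cross-conjugated dienone | C/C=C(/C)C(=O)O[C@H]1C[C@@H](O[Si](C)(C)C(C)(C)C)C2=CC(=O)C=C[C@]2(C)[C@H]1C
F4 | step 12 | 7-iodo cross-conjugated dienone | C/C=C(/C)C(=O)O[C@H]1C[C@@H](O[Si](C)(C)C(C)(C)C)C2=CC(=O)C(I)=C[C@]2(C)[C@H]1C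
F5 | step 14 | 7-isopropylidene-9-en-8-one | C/C=C(/C)C(=O)O[C@H]1C[C@@H](O[Si](C)(C)C(C)(C)C)C2=CC(=O)C(=C(C)C)C[C@]2(C)[C@H]1C
F6 | step 14 | C1 tert-butyldimethylsilyl ether of the target | C/C=C(/C)C(=O)O[C@H]1C[C@@H](O[Si](C)(C)C(C)(C)C)C2=CC(=O)C(C(C)(C)OO)=C[C@]2(C)[C@H]1C
F7 | step 5 | Evans syn aldol adduct, (2S,3R,5R)-configured N-acyl oxazolidinone | O[C@@H]([C@H](C)C(=O)N1C(=O)OC[C@@H]1Cc1ccccc1)C[C@@H](O[Si](C)(C)C(C)(C)C)C#C[Si](C)(C)C
F8 | step 5 | Weinreb amide | O[C@@H]([C@H](C)C(=O)N(C)OC)C[C@@H](O[Si](C)(C)C(C)(C)C)C#C[Si](C)(C)C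
F9 | step 5 | β-hydroxy methyl ketone | O[C@@H]([C@H](C)C(C)=O)C[C@@H](O[Si](C)(C)C(C)(C)C)C#C[Si](C)(C)C
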